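## Structural features

The target has one benzene ring with a 1,2,4,5 substitution pattern: the aryl tiglate oxygen on C1, an oxirane on C2, a methoxy group on C4 and a methyl group on C5. The oxirane is attached to the arene through its fully substituted carbon (C2'), which also carries a CH2O–isobutyryl arm. The oxirane CH2 and this arm are both CH2–O groups, so C2' is a quaternary stereocentre whose two one-carbon arms differ only in what their oxygen carries. C2' is the only stereocentre, (R), with no neighbouring centre to relay from, so it must be set by catalyst or reagent control. Three groups are fragile: the tertiary benzylic oxirane on an electron-rich ring (acid-labile, and open to attack by an unmasked ortho phenol oxygen), the aryl tiglate (an activated ester that will not survive hydride, alkoxide or amine reagents, and whose conjugation can be lost under strongly basic acylation), and the primary isobutyrate (able to migrate to a nearby alkoxide). The difficulty is to make the benzylic quaternary C–O centre as one enantiomer and to tell apart the phenolic, primary and oxirane oxygens without ever leaving a phenoxide beside a leaving group. The key step uses the fact that C2' sits on the arene carbon ortho to the phenolic oxygen and bears one oxygen and two one-carbon arms: this is the imprint of a phenol ortho carbon adding to the ketone of a pyruvate whose ester and CH2Br groups become the two arms.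

## Logic of the disconnections

11 ⇒ 9 + 10. The aryl O–C(acyl) bond of the unsaturated ester is cut first. Such an aryl ester would be lost to hydride, alkoxide or amine reagents and would migrate to any neighbouring alkoxide, so it has to be the last bond made. The cut removes the unsaturated acyl unit and leaves a phenol. The forward acylation must outrun attack of the ortho oxygen on the oxirane and must not deconjugate the acyl group.

9 ⇒ 8. The phenolic O–H is exchanged for an O–allyl bond. An ether is needed because acyl and silyl groups on this oxygen would shift to the benzylic alkoxide formed during ring closure, whereas an allyl group cannot. This leaves a compound with no acidic or nucleophilic oxygen. The forward removal must be nearly neutral, so that oxirane and ester survive and the phenol stays protonated.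

8 ⇒ 6 + 7. The primary O–C(acyl) bond of the saturated ester is cut. 6 has a single free hydroxyl, so no selectivity question arises. The forward step needs an acylation whose acidic by-product is too weak to open the oxirane.

6 ⇒ 5 ⇒ 4. The hydroxymethyl group is traced back to an ethyl ester (5), and the oxirane O–CH2 bond of 5 is cut to give the bromohydrin 4. The C–O bond at the stereocentre is never touched, so configuration passes through unchanged. Both arms of the quaternary carbon are now an ester and a CH2Br group, the substitution of a bromopyruvate. The forward step needs the tertiary alkoxide to displace bromide before hydride is added, and it needs the phenol to be etherified already; a free phenoxide would take the bromide itself in a five-membered closure to a dihydrobenzofuran.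

4 ⇒ 3. The O–allyl bond is cut. Because of the hazard just named, the allyl group cannot be put on with carbonate base and an allyl halide. The forward step therefore uses an allyl carbonate under neutral palladium catalysis, where the phenoxide exists only as a short-lived ion pair with its own electrophile.

3 ⇒ 1 + 2. The aryl C–C(quaternary) bond is cut. This reduces the problem to two commercial compounds and places the creation of the only stereocentre in the same step as the only skeletal bond. The forward step must be ortho-selective for the carbon para to the ring methyl, enantioface-selective at the ketone, and chemoselective for the ketone over the CH2Br carbon.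

## Other disconnections considered

Alternative 1: The cut goes through the arene: three ring C–C bonds are broken so that the benzene ring is assembled from pentacarbonyl[methoxy(isopropenyl)carbene]chromium A1, the terminal alkyne [(R)-2-ethynyloxiran-2-yl]methyl 2-methylpropanoate A2 and one carbonyl ligand.
- Forward key step: heating A1 with A2 (Dötz benzannulation) would join the carbene carbon to the alkyne CH, the substituted alkyne carbon to CO, and CO to the alkene CH2. After decomplexation this would give the para-methoxyphenol A3, which is the same compound as 9.
- In its favour: the 1,2,4,5 pattern is written into the components, the phenol and the methyl ether are differentiated from the start, and the sequence is convergent and ends one step from the target.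
- Against it here: the stereocentre is imported, not made. A2 is a quaternary propargylic oxirane that would need its own multi-step asymmetric synthesis and is at least as hard as the problem it replaces. A propargylic oxirane would face low-valent chromium at 45–60 °C (risk of SN2'-type opening), and insertion next to a quaternary carbon is slow and invites cyclobutenone and furan side paths. The product is the least stable intermediate of the chosen route (free ortho phenol beside the oxirane), formed bound to a Cr(CO)3 fragment that must be removed oxidatively without oxidising the hydroquinone monoether. Stoichiometric chromium is a further burden.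
- Comparison: on regiochemical certainty of the arene pattern this alternative is the better plan, since the chosen route depends on delivery to one of two ortho carbons; on convergence it is the equal. On stereocontrol the chosen plan is stronger, because it creates the centre catalytically from achiral partners. Mechanistically the chosen step makes one bond in one coordination sphere, whereas the benzannulation strings alkyne insertion, CO insertion and electrocyclisation together in the presence of a strained electrophile. In step count the alternative is longer (about two steps to A1, an estimated five or more to A2, then the final acylation) than six.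

Alternative 2: The cut is the C(quaternary)–CH2OH bond, leaving the monosubstituted oxirane (R)-2-[5-methoxy-4-methyl-2-(triisopropylsilyloxy)phenyl]oxirane A4.
- Forward key step: deprotonation of the benzylic oxirane C–H of A4 with a sec-alkyllithium/diamine base near −98 °C and trapping of the oxiranyllithium with monomeric formaldehyde A5 would give [(S)-2-[5-methoxy-4-methyl-2-(triisopropylsilyloxy)phenyl]oxiran-2-yl]methanol A6 with retention.
- In its favour: the stereocentre of A4 is a simple secondary benzylic one, for which dependable asymmetric methods exist (enantioselective reduction of an α-halo ketone followed by closure). The oxirane is in place before the quaternary centre is made, so no halohydrin stage is needed. A6 is the silyl analogue of 6, so the endgame is the same.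
- Against it here: the electron-rich, ortho-substituted aryl group lowers the acidity of the benzylic proton and the lifetime of the carbenoid-like oxiranyllithium (eliminative dimerisation, ring opening). The ortho silyloxy group is placed for an anionic O-to-C silyl shift onto the lithiated carbon, and the methoxy group and ring methyl offer competing lithiation sites. Gaseous formaldehyde and −98 °C are demanding. A4 itself would need about five steps from 1, during which an ortho phenol again sits beside a halohydrin or oxirane.
- Comparison: on predictability of the enantioselectivity this alternative is the better one (a mature asymmetric reduction against an extension of a titanium–BINOL Friedel–Crafts addition); on the endgame it is equal. On mechanism it is more delicate, because retention depends on the configurational and chemical stability of a lithiated oxirane, whereas the chosen step is a closed-shell, Lewis-acid-templated addition at −20 to 0 °C. On step economy it is longer (about nine or ten steps against six).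

Alternative 3: The cut is the O–C(acyl) bond of the isobutyrate, made at the stage of the prochiral triol 2-[2-(allyloxy)-5-methoxy-4-methylphenyl]propane-1,2,3-triol A7, whose two CH2OH arms are enantiotopic.
- Forward key step: a lipase would transfer the isobutyryl group from vinyl isobutyrate A8 to one arm, giving (R)-2-[2-(allyloxy)-5-methoxy-4-methylphenyl]-2,3-dihydroxypropyl 2-methylpropanoate A9. Sulfonylation of the remaining primary hydroxyl and closure from the tertiary oxygen would then lead to 8.
- In its favour: the enzyme would set the stereocentre and install the target's own isobutyrate in one event. A desymmetrisation can in principle convert all material to one enantiomer, and over-acylation to the achiral diester can sharpen the purity of the monoester. The conditions are mild and metal-free, and A7 is achiral and reachable from 1 in about three non-stereoselective steps.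
- Against it here: recognition of enantiotopic arms at a fully substituted carbinol carbon bearing a bulky ortho-substituted aryl group cannot be predicted, and neither the level nor the hand of selectivity is assured without enzyme screening. A9 can racemise by acyl migration between the two primary oxygens through the tertiary hydroxyl, most dangerously under the basic sulfonylation and closure that must follow.
- Comparison: on economy at the stereo-defining step this alternative is the better one, since stereocentre and ester arrive together and no chiral metal catalyst is needed; the endgame from 8 is equal. On structure it uses a hidden symmetry that the chosen plan does not need. On mechanism the chosen plan fixes the configuration in a C–C bond-forming step, after which no bond to the quaternary carbon is broken, whereas A9 stays stereochemically labile until the ring is closed. In step count the alternative is longer (about eight against six).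

Key step: step 1

Assumption: one enantiomer of the ligand is taken, by analogy with related titanium–BINOL additions, to give the (S)-carbinol 3; the facial sense is to be established on the first run.
Remark on the chemistry: after step 1 no bond to the quaternary carbon is made or broken; the change of descriptor between S (3, 4, 6) and R (5, 8, 9, 11) reflects only changes in substituent priority.

Step 1
Reactants: 1 4-methoxy-3-methylphenol; 2 ethyl bromopyruvate (ethyl 3-bromo-2-oxopropanoate)
Product: 3 ethyl (S)-3-bromo-2-hydroxy-2-(2-hydroxy-5-methoxy-4-methylphenyl)propanoate
Conditions: BINOL (11 mol%, enantiomer chosen for (S)-3), Ti(OiPr)4 (10 mol%), 4 Å MS, CH2Cl2, −20 to 0 °C, slow addition of 2 (1.2 equiv); aq. NH4Cl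
Reagents that add atoms: none
Why: Friedel–Crafts ortho-hydroxyalkylation of a phenol by an activated α-keto ester under chiral titanium–BINOL catalysis. Phenol 1 exchanges for isopropoxide on the tetravalent titanium of BINOL–Ti(OiPr)2, and 2 binds through its ketone and ester carbonyls as a five-membered chelate. The ortho carbon of the titanium aryloxide attacks the ketone carbon inside this coordination sphere through a six-membered array, and the cyclohexadienone formed tautomerises back to the phenol; no ring closes, so no mode of ring closure applies. The closest known reactions are the titanium–BINOL-catalysed ortho additions of phenols to glyoxylates and trifluoropyruvate and the ortho-hydroxyalkylation of titanium phenoxides with pyruvate esters, and bromopyruvate is a further halogen-activated member of that electrophile class. The one new stereocentre, the quaternary carbinol carbon, is controlled by the chosen enantiomer of the BINOLate ligand, which leaves one enantioface of the chelated ketone open to the aryloxide and should give the (S) configuration. Regioselectivity is needed between C-2 and C-6 of 1 and against O-alkylation: the para position is blocked by methoxy, C-2 is flanked by the ring methyl, and delivery from titanium directs the new bond to C-6. Chemoselectivity for the ketone over the CH2Br carbon rests on the absence of base (no free phenoxide for SN2) and on the extra electrophilicity that bromine gives the ketone, which also permits a temperature low enough to hold back the ligand-free background reaction.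

Step 2
Reactants: 3 ethyl (S)-3-bromo-2-hydroxy-2-(2-hydroxy-5-methoxy-4-methylphenyl)propanoate
Product: 4 ethyl (S)-2-[2-(allyloxy)-5-methoxy-4-methylphenyl]-3-bromo-2-hydroxypropanoate
Conditions: allyl ethyl carbonate (1.2 equiv), Pd(PPh3)4 (2 mol%), THF, rt; filtration through silica
Reagents that add atoms: allyl ethyl carbonate, C=CCOC(=O)OCC
Why: Tsuji–Trost O-allylation of a phenol: zerovalent palladium ionises the carbonate, CO2 is lost, the ethoxide formed takes the phenolic proton and the phenoxide–allylpalladium ion pair collapses to the aryl allyl ether. No stoichiometric base is present, so phenoxide does not build up beside the CH2Br group (a carbonate/allyl halide protocol would invite 5-exo-tet closure to a dihydrobenzofuran), and the hindered tertiary hydroxyl should not be allylated.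

Step 3
Reactants: 4 ethyl (S)-2-[2-(allyloxy)-5-methoxy-4-methylphenyl]-3-bromo-2-hydroxypropanoate
Product: 6 [(S)-2-[2-(allyloxy)-5-methoxy-4-methylphenyl]oxiran-2-yl]methanol, via glycidic ester 5 (not isolated)
Conditions: K2CO3 (1.5 equiv), EtOH, 0 °C to rt; then NaBH4 (2 equiv), 0 °C; neutral work-up
Reagents that add atoms: none
Why: Base-induced halohydrin closure (3-exo-tet; the tertiary alkoxide displaces bromide and the C–O bond at the stereocentre is untouched, so configuration is retained) followed by NaBH4 reduction of the α-oxygenated, hence activated, ester. Ethanol makes any ester exchange degenerate, and a Payne rearrangement of 6 would regenerate the same enantiomer, because inversion at the quaternary carbon is coupled to exchange of its two CH2O arms.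

Step 4
Reactants: 6 [(S)-2-[2-(allyloxy)-5-methoxy-4-methylphenyl]oxiran-2-yl]methanol; 7 isobutyryl chloride
Product: 8 [(R)-2-[2-(allyloxy)-5-methoxy-4-methylphenyl]oxiran-2-yl]methyl 2-methylpropanoate
Conditions: Et3N (1.5 equiv), DMAP (5 mol%), CH2Cl2, 0 °C
Reagents that add atoms: none
Why: DMAP-catalysed O-acylation of the only free hydroxyl; triethylammonium chloride is too weak an acid to open the oxirane, and the stereocentre is not involved.

Step 5
Reactants: 8 [(R)-2-[2-(allyloxy)-5-methoxy-4-methylphenyl]oxiran-2-yl]methyl 2-methylpropanoate
Product: 9 [(R)-2-(2-hydroxy-5-methoxy-4-methylphenyl)oxiran-2-yl]methyl 2-methylpropanoate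
Conditions: Pd(PPh3)4 (5 mol%), morpholine (3 equiv), THF, rt; pH 7 buffer, Et3N-deactivated silica, used at once
Reagents that add atoms: none
Why: Tsuji–Trost deallylation: zerovalent palladium ionises the aryl allyl ether and morpholine captures the allyl fragment. Morpholine is too weak a base to deprotonate the phenol to a significant extent, attack of the phenol oxygen on the oxirane CH2 would be a geometrically disfavoured 5-endo opening, and the esters and oxirane should be inert at room temperature.

Step 6
Reactants: 9 [(R)-2-(2-hydroxy-5-methoxy-4-methylphenyl)oxiran-2-yl]methyl 2-methylpropanoate; 10 tigloyl chloride ((E)-2-methylbut-2-enoyl chloride)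
Product: 11 2-[(R)-2-[(isobutyryloxy)methyl]oxiran-2-yl]-4-methoxy-5-methylphenyl (E)-2-methylbut-2-enoate (target)
Conditions: pyridine (3 equiv), DMAP (10 mol%), CH2Cl2, −20 to 0 °C
Reagents that add atoms: none
Why: Nucleophilic catalysis (acylpyridinium) should acylate the neutral phenol quickly at low temperature. Pyridine is used instead of a trialkylamine to avoid dehydrochlorination of 10 to a vinylketene, which would give the deconjugated 2-methylbut-3-enoate; the E geometry of 10 is the thermodynamically preferred one and is carried through, and the stereocentre is not involved.

Compound list
1 | 4-methoxy-3-methylphenol | Cc1cc(O)ccc1OC | starting material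
2 | ethyl bromopyruvate (ethyl 3-bromo-2-oxopropanoate) | CCOC(=O)C(=O)CBr | starting material
3 | ethyl (S)-3-bromo-2-hydroxy-2-(2-hydroxy-5-methoxy-4-methylphenyl)propanoate | Oc1cc(C)c(OC)cc1[C@](O)(C(=O)OCC)CBr | intermediate
4 | ethyl (S)-2-[2-(allyloxy)-5-methoxy-4-methylphenyl]-3-bromo-2-hydroxypropanoate | C=CCOc1cc(C)c(OC)cc1[C@](O)(C(=O)OCC)CBr | intermediate
5 | ethyl (R)-2-[2-(allyloxy)-5-methoxy-4-methylphenyl]oxirane-2-carboxylate | C=CCOc1cc(C)c(OC)cc1[C@]1(C(=O)OCC)CO1 | intermediate (not isolated)
6 | [(S)-2-[2-(allyloxy)-5-methoxy-4-methylphenyl]oxiran-2-yl]methanol | C=CCOc1cc(C)c(OC)cc1[C@]1(CO)CO1 | intermediate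
7 | isobutyryl chloride | CC(C)C(Cl)=O | starting material
8 | [(R)-2-[2-(allyloxy)-5-methoxy-4-methylphenyl]oxiran-2-yl]methyl 2-methylpropanoate | C=CCOc1cc(C)c(OC)cc1[C@]1(COC(=O)C(C)C)CO1 | intermediate
9 | [(R)-2-(2-hydroxy-5-methoxy-4-methylphenyl)oxiran-2-yl]methyl 2-methylpropanoate | Oc1cc(C)c(OC)cc1[C@]1(COC(=O)C(C)C)CO1 | intermediate
10 | tigloyl chloride ((E)-2-methylbut-2-enoyl chloride) | C/C=C(\C)C(Cl)=O | starting material
11 | 2-[(R)-2-[(isobutyryloxy)methyl]oxiran-2-yl]-4-methoxy-5-methylphenyl (E)-2-methylbut-2-enoate | C/C=C(\C)C(=O)Oc1cc(C)c(OC)cc1[C@]1(COC(=O)C(C)C)CO1 | target

Total step count: 6. Longest linear sequence: 6 steps (1 → 3 → 4 → 6 → 8 → 9 → 11, with 2, 7 and 10 joined along the way).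

Steps least certain to work

Step 1 (key step). The most likely failure is erosion of enantioselectivity through a ligand-free pathway. Product 3 offers titanium a phenol, a carbinol and an ester oxygen and can hold the metal as a chelate, which slows turnover and lets BINOL-free titanium aryloxides carry a racemic background reaction. O-Alkylation at CH2Br, lactonisation of 3 onto its phenol and isopropoxide exchange at the ester are further possible losses. Fallback (sets out from 1, returns at 6): auxiliary control with stoichiometric titanium, which needs no turnover. (−)-Menthyl bromopyruvate F1 (from commercial bromopyruvic acid and (−)-menthol, TsOH, toluene, azeotropic removal of water) is added to the titanium aryloxide made from 1 and TiCl4 in CH2Cl2 at −30 °C. This ortho-hydroxyalkylation of titanium phenoxides with chiral pyruvate esters should give the menthyl (S)-bromohydrin ester F2 after removal of the minor diastereomer by crystallisation or chromatography; the other menthol antipode is used if the induction runs the opposite way. Allylation as in step 2 would give the allyl ether F3, NaH in THF at 0 °C would close the menthyl glycidate F4, and LiBH4 in THF would release the auxiliary and deliver 6.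

Step 2. The most likely failure is displacement of bromide by the phenoxide that exists briefly in the allylpalladium ion pair (five-membered ring closure), or slow re-ionisation of 4 by the catalyst leading to C-allylation. Fallback (sets out from 3, returns at 9): a silyl ether and a halophilic ring closure, so that neither phenoxide nor palladium is present. TIPSCl and imidazole in DMF should give the silyl ether F5. Ag2O in DME would close the oxirane by silver-assisted removal of bromide without a free alkoxide, which would otherwise trigger an O-to-O silyl shift, giving glycidic ester F6. NaBH4 in EtOH at 0 °C would give epoxy alcohol F7 (the same compound as A6), acylation with 7 as in step 4 would give ester F8, and Bu4NF buffered with AcOH in THF at 0 °C would remove the silyl group and return 9.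

Step 3. The most likely failure is alkoxide opening of the activated glycidic ester 5 at its CH2 terminus before hydride is added, or incomplete closure at the moment of reduction, either of which would give mixtures. Fallback (sets out from 4, returns at 6): the order is reversed. iBu2AlH (toluene/CH2Cl2, −78 °C) would reduce the ester of 4 under non-basic conditions to the bromo diol F9. NaH in THF at 0 °C would then close the oxirane from the tertiary oxygen, three-membered closure being faster than the four-membered alternative from the primary oxygen, to give 6.

Step 5. The most likely failure is opening of the oxirane once the ortho phenol is unmasked: cyclisation through the phenoxide to a 3-hydroxy-2,3-dihydrobenzofuran, or quinone-methide-type ionisation on silica. The hazard runs through deallylation, isolation and the acylation of step 6; sluggish ionisation of the electron-rich aryl allyl ether is a second concern. Fallback (sets out from 8, returns at 11): trans-protection without a free phenol. Pd(PPh3)4 with Bu3SnH (1.05 equiv) in CH2Cl2 would cleave the allyl ether by hydrostannolysis to the covalent tributylstannyl aryl ether F10, which is neither basic nor nucleophilic toward the oxirane. Once the stannane is consumed, 10 is added to the same flask and should acylate the tin phenoxide to give 11 directly.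

Further compounds
F1 | step 1 | (1R,2S,5R)-2-isopropyl-5-methylcyclohexyl 3-bromo-2-oxopropanoate | C[C@@H]1CC[C@H]([C@@H](C1)OC(=O)C(=O)CBr)C(C)C
F2 | step 1 | (1R,2S,5R)-2-isopropyl-5-methylcyclohexyl (S)-3-bromo-2-hydroxy-2-(2-hydroxy-5-methoxy-4-methylphenyl)propanoate | C[C@@H]1CC[C@H]([C@@H](C1)OC(=O)[C@](O)(CBr)c2cc(OC)c(C)cc2O)C(C)C
F3 | step 1 | (1R,2S,5R)-2-isopropyl-5-methylcyclohexyl (S)-2-[2-(allyloxy)-5-methoxy-4-methylphenyl]-3-bromo-2-hydroxypropanoate | C[C@@H]1CC[C@H]([C@@H](C1)OC(=O)[C@](O)(CBr)c2cc(OC)c(C)cc2OCC=C)C(C)C
F4 | step 1 | (1R,2S,5R)-2-isopropyl-5-methylcyclohexyl (R)-2-[2-(allyloxy)-5-methoxy-4-methylphenyl]oxirane-2-carboxylate | C[C@@H]1CC[C@H]([C@@H](C1)OC(=O)[C@]2(CO2)c3cc(OC)c(C)cc3OCC=C)C(C)C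
F5 | step 2 | ethyl (S)-3-bromo-2-hydroxy-2-[5-methoxy-4-methyl-2-(triisopropylsilyloxy)phenyl]propanoate | CC(C)[Si](C(C)C)(C(C)C)Oc1cc(C)c(OC)cc1[C@](O)(C(=O)OCC)CBr
F6 | step 2 | ethyl (R)-2-[5-methoxy-4-methyl-2-(triisopropylsilyloxy)phenyl]oxirane-2-carboxylate | CC(C)[Si](C(C)C)(C(C)C)Oc1cc(C)c(OC)cc1[C@]1(C(=O)OCC)CO1
F7 | step 2 | [(S)-2-[5-methoxy-4-methyl-2-(triisopropylsilyloxy)phenyl]oxiran-2-yl]methanol | CC(C)[Si](C(C)C)(C(C)C)Oc1cc(C)c(OC)cc1[C@]1(CO)CO1
F8 | step 2 | [(R)-2-[5-methoxy-4-methyl-2-(triisopropylsilyloxy)phenyl]oxiran-2-yl]methyl 2-methylpropanoate | CC(C)[Si](C(C)C)(C(C)C)Oc1cc(C)c(OC)cc1[C@]1(COC(=O)C(C)C)CO1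
F9 | step 3 | (S)-2-[2-(allyloxy)-5-methoxy-4-methylphenyl]-3-bromopropane-1,2-diol | C=CCOc1cc(C)c(OC)cc1[C@](O)(CO)CBr
F10 | step 5 | [(R)-2-[5-methoxy-4-methyl-2-(tributylstannyloxy)phenyl]oxiran-2-yl]methyl 2-methylpropanoate | CCCC[Sn](CCCC)(CCCC)Oc1cc(C)c(OC)cc1[C@]1(COC(=O)C(C)C)CO1
A1 | alternative 1 | pentacarbonyl[methoxy(prop-1-en-2-yl)carbene]chromium | C=C(C)C(OC)=[Cr](=C=O)(=C=O)(=C=O)(=C=O)=C=O
A2 | alternative 1 | [(R)-2-ethynyloxiran-2-yl]methyl 2-methylpropanoate | C#C[C@]1(COC(=O)C(C)C)CO1
A3 | alternative 1 | [(R)-2-(2-hydroxy-5-methoxy-4-methylphenyl)oxiran-2-yl]methyl 2-methylpropanoate | Oc1cc(C)c(OC)cc1[C@]1(COC(=O)C(C)C)CO1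
A4 | alternative 2 | (R)-2-[5-methoxy-4-methyl-2-(triisopropylsilyloxy)phenyl]oxirane | CC(C)[Si](C(C)C)(C(C)C)Oc1cc(C)c(OC)cc1[C@@H]1CO1
A5 | alternative 2 | formaldehyde | C=O
A6 | alternative 2 | [(S)-2-[5-methoxy-4-methyl-2-(triisopropylsilyloxy)phenyl]oxiran-2-yl]methanol | CC(C)[Si](C(C)C)(C(C)C)Oc1cc(C)c(OC)cc1[C@]1(CO)CO1
A7 | alternative 3 | 2-[2-(allyloxy)-5-methoxy-4-methylphenyl]propane-1,2,3-triol | C=CCOc1cc(C)c(OC)cc1C(O)(CO)CO
A8 | alternative 3 | vinyl isobutyrate | C=COC(=O)C(C)C
A9 | alternative 3 | (R)-2-[2-(allyloxy)-5-methoxy-4-methylphenyl]-2,3-dihydroxypropyl 2-methylpropanoate | C=CCOc1cc(C)c(OC)cc1[C@](O)(COC(=O)C(C)C)CO
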